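**Retrosynthetic overview**
- The target is reached by global O-debenzylation of the 5,7,3'-tri-O-benzyl flavone 14.
- Ring C, the only ring built, is closed last by oxidative cyclisation of the 2'-hydroxychalcone 12; rings A and B are bought as arenes.
- The key C–C bond (Cα–Cβ of the chalcone) comes from a Claisen–Schmidt aldol condensation of ring A ketone 10 with ring B aldehyde 8.
- Aldehyde 8 comes from syringol 1 by acetylation, formylation, bromination, CuBr-catalysed methanolysis and benzylation.
- Ketone 10 comes from phloroacetophenone 9 by selective dibenzylation.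

Assumption: the target has no stereocentre, so the achiral compound itself is the required single stereoisomer; the only stereo-element in the route is the E alkene of 12.

**Step 1**
Reactants: 1 2,6-dimethoxyphenol (syringol)
Product: 2 2,6-dimethoxyphenyl acetate
Conditions: Ac2O, pyridine, DMAP (cat.), rt
Reagents that add atoms: acetic anhydride, CC(=O)OC(C)=O
Why: DMAP-catalysed O-acetylation (nucleophilic acyl substitution) turns the phenol oxygen into a weak donor, so later electrophilic substitution is steered by the two methoxy groups and not para to the phenol oxygen.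

**Step 2**
Reactants: 2 2,6-dimethoxyphenyl acetate
Product: 4 3-acetoxy-2,4-dimethoxybenzaldehyde, via chloro ether 3 (not isolated)
Conditions: Cl2CHOMe, TiCl4, CH2Cl2, −10 to 0 °C; then ice/H2O
Reagents that add atoms: dichloromethyl methyl ether, COC(Cl)Cl; water, O
Why: Rieche formylation (Friedel–Crafts-type electrophilic aromatic substitution) attacks the carbon ortho to one methoxy, para to the other and meta to the acetoxy group, and the α-chloro ether is hydrolysed to the aldehyde on aqueous work-up.

**Step 3**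
Reactants: 4 3-acetoxy-2,4-dimethoxybenzaldehyde
Product: 5 3-acetoxy-5-bromo-2,4-dimethoxybenzaldehyde
Conditions: Br2, NaOAc, AcOH, rt to 40 °C
Reagents that add atoms: bromine, BrBr
Why: Electrophilic aromatic bromination goes to C5 (ortho to 4-OMe, para to 2-OMe, meta to CHO), whereas C6 is ortho to the formyl group and activated only by the weak para acetoxy group.

**Step 4**
Reactants: 5 3-acetoxy-5-bromo-2,4-dimethoxybenzaldehyde
Product: 7 3-hydroxy-2,4,5-trimethoxybenzaldehyde, via sodium bromophenoxide 6 (not isolated)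
Conditions: NaOMe (5 equiv, 25% in MeOH), CuBr (15 mol%), DMF, 105 °C, N2; then 2 M HCl
Reagents that add atoms: sodium methoxide, C[O-].[Na+]
Why: Methoxide first removes the acetate by transesterification, then CuBr catalyses Ullmann-type methanolysis of the aryl bromide (the 5-bromovanillin to syringaldehyde process), which the non-enolisable electron-rich aldehyde should tolerate.

**Step 5**
Reactants: 7 3-hydroxy-2,4,5-trimethoxybenzaldehyde
Product: 8 3-(benzyloxy)-2,4,5-trimethoxybenzaldehyde
Conditions: BnBr, K2CO3, DMF, 50 °C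
Reagents that add atoms: benzyl bromide, BrCc1ccccc1
Why: Williamson ether synthesis (SN2) on the only free phenol installs a group that survives KOH and hot I2/DMSO and leaves by hydrogenolysis at the end.

**Step 6**
Reactants: 9 2,4,6-trihydroxyacetophenone (dried)
Product: 10 1-[2,4-bis(benzyloxy)-6-hydroxyphenyl]ethanone
Conditions: BnBr (2.05 equiv), K2CO3 (2.2 equiv), DMF, 0 °C to rt
Reagents that add atoms: benzyl bromide, BrCc1ccccc1
Why: Williamson etherification stops after two benzylations because the remaining ortho hydroxyl is strongly hydrogen-bonded to the ketone carbonyl and is the least nucleophilic.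

**Step 7**
Reactants: 10 1-[2,4-bis(benzyloxy)-6-hydroxyphenyl]ethanone; 8 3-(benzyloxy)-2,4,5-trimethoxybenzaldehyde
Product: 12 (E)-1-[2,4-bis(benzyloxy)-6-hydroxyphenyl]-3-[3-(benzyloxy)-2,4,5-trimethoxyphenyl]prop-2-en-1-one, via aldol adduct 11 (not isolated)
Conditions: KOH (50% aq, 15 equiv), EtOH/THF, rt, 48–72 h; then cold 1 M HCl
Reagents that add atoms: none
Why: Claisen–Schmidt crossed aldol condensation in which only the methyl ketone can enolise and only the aldehyde is electrophilic; E1cB dehydration of the racemic aldol gives the thermodynamically favoured E enone, so no stereocentre remains.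

**Step 8**
Reactants: 12 (E)-1-[2,4-bis(benzyloxy)-6-hydroxyphenyl]-3-[3-(benzyloxy)-2,4,5-trimethoxyphenyl]prop-2-en-1-one
Product: 14 5,7-bis(benzyloxy)-2-[3-(benzyloxy)-2,4,5-trimethoxyphenyl]-4H-chromen-4-one, via flavanone 13 (not isolated)
Conditions: I2 (10 mol%), DMSO, 130 °C, 2–4 h; then aq Na2S2O3
Reagents that add atoms: none
Why: I2/DMSO oxidative cyclisation: oxa-Michael closure of the 2'-hydroxychalcone to the racemic flavanone, α-iodination and loss of HI give the aromatic chromone ring C, with DMSO re-oxidising HI to I2 and the C2 stereocentre destroyed.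

**Step 9**
Reactants: 14 5,7-bis(benzyloxy)-2-[3-(benzyloxy)-2,4,5-trimethoxyphenyl]-4H-chromen-4-one
Product: 15 5,7,3'-trihydroxy-2',4',5'-trimethoxyflavone
Conditions: H2 (1 atm), 10% Pd/C, THF/MeOH, rt, stopped at full debenzylation
Reagents that add atoms: none
Why: Catalytic hydrogenolysis of the three benzyl aryl ethers is much faster than reduction of the vinylogous-ester C2=C3 bond and leaves the methyl ethers untouched, giving the achiral target.

**Compound list**
1 | 2,6-dimethoxyphenol (syringol) | COc1cccc(OC)c1O | starting material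
2 | 2,6-dimethoxyphenyl acetate | COc1cccc(OC)c1OC(C)=O | intermediate
3 | 3-[chloro(methoxy)methyl]-2,6-dimethoxyphenyl acetate (racemic, not isolated) | COC(Cl)c1ccc(OC)c(OC(C)=O)c1OC | intermediate
4 | 3-acetoxy-2,4-dimethoxybenzaldehyde | COc1ccc(C=O)c(OC)c1OC(C)=O | intermediate
5 | 3-acetoxy-5-bromo-2,4-dimethoxybenzaldehyde | COc1c(Br)cc(C=O)c(OC)c1OC(C)=O | intermediate
6 | 5-bromo-3-hydroxy-2,4-dimethoxybenzaldehyde sodium salt (not isolated) | COc1c(Br)cc(C=O)c(OC)c1[O-].[Na+] | intermediate
7 | 3-hydroxy-2,4,5-trimethoxybenzaldehyde | COc1cc(C=O)c(OC)c(O)c1OC | intermediate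
8 | 3-(benzyloxy)-2,4,5-trimethoxybenzaldehyde | COc1cc(C=O)c(OC)c(OCc2ccccc2)c1OC | intermediate
9 | 2,4,6-trihydroxyacetophenone (phloroacetophenone) | CC(=O)c1c(O)cc(O)cc1O | starting material
10 | 1-[2,4-bis(benzyloxy)-6-hydroxyphenyl]ethanone | CC(=O)c1c(O)cc(OCc2ccccc2)cc1OCc1ccccc1 | intermediate
11 | 1-[2,4-bis(benzyloxy)-6-hydroxyphenyl]-3-[3-(benzyloxy)-2,4,5-trimethoxyphenyl]-3-hydroxypropan-1-one (racemic, not isolated) | COc1cc(C(O)CC(=O)c2c(O)cc(OCc3ccccc3)cc2OCc2ccccc2)c(OC)c(OCc2ccccc2)c1OC | intermediate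
12 | (E)-1-[2,4-bis(benzyloxy)-6-hydroxyphenyl]-3-[3-(benzyloxy)-2,4,5-trimethoxyphenyl]prop-2-en-1-one | COc1cc(/C=C/C(=O)c2c(O)cc(OCc3ccccc3)cc2OCc2ccccc2)c(OC)c(OCc2ccccc2)c1OC | intermediate
13 | 5,7-bis(benzyloxy)-2-[3-(benzyloxy)-2,4,5-trimethoxyphenyl]chroman-4-one (racemic, not isolated) | COc1cc(C2CC(=O)c3c(OCc4ccccc4)cc(OCc4ccccc4)cc3O2)c(OC)c(OCc2ccccc2)c1OC | intermediate
14 | 5,7-bis(benzyloxy)-2-[3-(benzyloxy)-2,4,5-trimethoxyphenyl]-4H-chromen-4-one | COc1cc(-c2cc(=O)c3c(OCc4ccccc4)cc(OCc4ccccc4)cc3o2)c(OC)c(OCc2ccccc2)c1OC | intermediate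
15 | 5,7,3'-trihydroxy-2',4',5'-trimethoxyflavone | COc1cc(-c2cc(=O)c3c(O)cc(O)cc3o2)c(OC)c(O)c1OC | target

**Totals**
Total step count: 9. Longest linear sequence: 8 steps (1, 2, 3, 4, 5, 7, 8, 9 from syringol); step 6 is a one-step side branch.

**Steps most likely to fail, with fallbacks**

Step 4 (methanolysis of the aryl bromide beside a free aldehyde; possible Cannizzaro-type loss or hydrodebromination). The fallback sets out from 5 and comes back at 7. The aldehyde is masked first: HC(OMe)3 and cat. TsOH in MeOH at rt give 3-acetoxy-5-bromo-2,4-dimethoxybenzaldehyde dimethyl acetal F1 (partial loss of the acetate here is harmless). The same NaOMe/CuBr/DMF treatment at 105 °C then gives 3-hydroxy-2,4,5-trimethoxybenzaldehyde dimethyl acetal F2, and dilute aqueous HCl on work-up releases aldehyde 7.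

Step 7 (aldol between a doubly ortho-substituted acetophenone phenoxide and a hindered, electron-rich aldehyde; slow or incomplete). The fallback sets out from 8, uses 10 as partner, and comes back at 14, bypassing 12. It replaces the aldol by an intermolecular Claisen condensation. Aldehyde 8 is oxidised with NaClO2, NaH2PO4 and 2-methyl-2-butene in t-BuOH/H2O to 3-(benzyloxy)-2,4,5-trimethoxybenzoic acid F3. Oxalyl chloride with cat. DMF in CH2Cl2 gives 3-(benzyloxy)-2,4,5-trimethoxybenzoyl chloride F4. This is added at −78 °C to the dianion of 10, made with LiN(SiMe3)2 (3.5 equiv) in THF, and acidic work-up gives 1-[2,4-bis(benzyloxy)-6-hydroxyphenyl]-3-[3-(benzyloxy)-2,4,5-trimethoxyphenyl]propane-1,3-dione F5. Cyclodehydration with cat. TsOH in toluene at reflux gives flavone 14.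

Step 8 (HI formed at 130 °C can cleave the 5-O-benzyl ether or iodinate the electron-rich rings). The fallback sets out from 12 and comes back at 14. The two events are separated: NaOAc in EtOH at reflux closes 12 to flavanone 13, which is isolated, and DDQ in 1,4-dioxane at reflux dehydrogenates it to 14 without any iodine or acid. New compound on this path: none F0.

**Further compounds**
F1 | step 4 | 3-acetoxy-5-bromo-2,4-dimethoxybenzaldehyde dimethyl acetal | COc1c(Br)cc(C(OC)OC)c(OC)c1OC(C)=O
F2 | step 4 | 3-hydroxy-2,4,5-trimethoxybenzaldehyde dimethyl acetal | COc1cc(C(OC)OC)c(OC)c(O)c1OC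
F3 | step 7 | 3-(benzyloxy)-2,4,5-trimethoxybenzoic acid | COc1cc(C(=O)O)c(OC)c(OCc2ccccc2)c1OC
F4 | step 7 | 3-(benzyloxy)-2,4,5-trimethoxybenzoyl chloride | COc1cc(C(=O)Cl)c(OC)c(OCc2ccccc2)c1OC
F5 | step 7 | 1-[2,4-bis(benzyloxy)-6-hydroxyphenyl]-3-[3-(benzyloxy)-2,4,5-trimethoxyphenyl]propane-1,3-dione | COc1cc(C(=O)CC(=O)c2c(O)cc(OCc3ccccc3)cc2OCc2ccccc2)c(OC)c(OCc2ccccc2)c1OC
F0 | step 8 | none | none
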